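Each closed, stirred vessel holds substrate, coupling partner and capture agent, and alder, elm and ash differ in the charge of capture agent.

    substrate + coupling partner ⇌ adduct (K1 = 0.89 L mol⁻¹, k1 = 0.0332 L mol⁻¹ s⁻¹)
    capture agent + adduct → trapped intermediate (k2 = 0.00524 L mol⁻¹ s⁻¹)
    coupling partner → decomposed reagent (k3 = 0.0596 s⁻¹)
    adduct → product (k4 = 0.0520 s⁻¹)

| flask | substrate | coupling partner | capture agent | time |
|---|---|---|---|---|
| alder | 0.51 M | 0.800 equiv | 0.0150 M | 12 min |
| elm | 0.51 M | 0.800 equiv | 0.0250 M | 12 min |
| ash | 0.51 M | 0.800 equiv | 0.0400 M | 12 min |

* [product] at the end for alder, elm, ash, in this order
* the course of these numbers from the first flask to the last (falls, then rises / rises all the way / hardly changes / falls all the way / rises, then falls)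

- "hardly changes" means that all values lie within two and a half points (for a concentration: within two and a half percent of the largest)
- run time (alder): 12 min

*What does the end state look like?*

The coupling partner is the limiting reagent, at 0.408 M against 0.51 M of substrate. In alder its half-life by decomposition alone is 0.19 min, and that of adduct by the product step alone is 0.22 min. Both are far shorter than the 12 min allowed. So I take the end to be the finished split of that charge, and I ask how it divides rather than how fast.

*How does it divide?*

At the start in alder, decomposition uses coupling partner 3.5 times as fast as the forward addition does. Adduct, once made, goes on at 0.0520 s⁻¹ or falls back at 0.0373 s⁻¹, so 58.2 % of it goes on. Together these send 14.2 % of the charge to product, which is 0.0579 M. That reckoning holds substrate at its charge, but substrate must fall, so I take my figure to be somewhat high.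

*But you vary the capture agent. Why should the row stay put?*

The capture step and the product step draw on the same adduct, so I compare their rates, and the adduct cancels. What remains is the capture constant 0.00524 L mol⁻¹ s⁻¹ times c(capture agent), a pseudo-first-order constant, over 0.0520 s⁻¹. This ratio, the trap share, is 0.151 % in alder and 0.403 % in ash. It also says what is trapped: while c(capture agent) stays near its charge, c(trapped intermediate) is the trap share times c(product). From alder to ash the share grows by 0.25 percentage points, and it stays far below one, so my answer for the course is: hardly changes.

The forecast gives 0.0544 M, 0.0544 M and 0.0543 M and calls the course hardly changes, on the ground that “The capture agent is only a minor sink”. Its figure stands below my 0.0579 M, and on the course we agree.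

The flasks give 0.0543 M, 0.0543 M and 0.0542 M, and the course hardly changes. Striking out the capture step changes the final product of ash by at most 0.3 percent. In alder, the trap share times the product gives 0.0161 % of the substrate charged as trapped intermediate, and the flask holds 0.0161 % after 12.0 min. In ash, the larger share gives 0.0428 %, and the flask holds 0.0427 % of trapped intermediate after 12.0 min.

The constants used here belong to no real substance, and the outcome is calculated.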